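The constants come from no measurement; what happens was integrated by code.

A small charge of free base, 0.800 equiv on Tuesday's and 1.60 equiv on Friday's, goes into a flask of electrophile at 0.10 M with 2.00 equiv of nucleophile, and I must say what it does to the electrophile in 15 min.

all flasks: electrophile 0.10 M; nucleophile 2.00 equiv; time 15 min

| charge | free base |
|---|---|
| Tuesday's | 0.800 equiv |
| Friday's | 1.60 equiv |

    2 electrophile → self-condensation product (k1 = 3.7 L mol⁻¹ min⁻¹)
    acid set free + free base ⇌ salt of the base, settled at all times (K2 = 32000 L mol⁻¹)
    nucleophile ⇌ dormant form (K3 = 11, k3 = 1.2 min⁻¹)
    electrophile + nucleophile → acid set free + target (k4 = 0.69 L mol⁻¹ min⁻¹)
    electrophile + target → side product (k5 = 3.3 L mol⁻¹ min⁻¹)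
    nucleophile + acid set free ⇌ protonated nucleophile, settled at all times (K6 = 13000 L mol⁻¹)

- a species is counted by the electrophile in it: one side product or self-condensation product counts as two
- where a step has two of a species, its rate is k times that concentration squared, and two are used at each turn
- run time (Tuesday's): 15 min

- part of the electrophile that has reacted at the end, Tuesday's
- part of the electrophile that has reacted at the end, Friday's
- what raising the equivalents of free base from its lowest to its highest value here does to the part of the electrophile that has reacted (changes below 5 percentage points count as none) (it rises / it falls / no change)

I reckon with two times: the run, 15 min, and the first half-life of the electrophile by self-condensation, 1.35 min. The run measured in these half-lives is 11.1, and a second-order loss leaves the fraction one over one plus that ratio.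

Coupling offers a third time, but its pseudo-first-order half-life on Tuesday's, 5.0 min with the nucleophile as charged, is longer than the self-condensation half-life. The nucleophile also passes into the dormant form with a forward half-life of 0.58 min. On Friday's, just after the start, self-condensation uses electrophile 5.4 times as fast as coupling does.

The free base reaches the electrophile through the acid set free by coupling, the slower loss at that moment, so I expect no change between the flasks. The ratio leaves 8.26% of the electrophile, which makes 91.7% reacted. Coupling and the side-product step use electrophile as well, so I commit to that as a floor.

The forecast stands a little above my figure, at 93.5% (92.5% to 94.5%) for Tuesday's and 93.6% (92.6% to 94.6%) for Friday's, with no change, holding that “doubling the base barely changes the small protonated-nucleophile fraction or the conversion”.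

The flasks give 93.5% on Tuesday's and 93.5% on Friday's, a shift of 0 percentage points, so the verdict is no change. Free base still free at the end is 89.0% of its charge on Tuesday's and 94.2% on Friday's. Tuesday's flask holds 6.5% of its electrophile against the 8.26% that a run of 11.1 first half-lives leaves by self-condensation alone. With electrophile at 0.060 M, equivalents and time as on Friday's, the first half-life by self-condensation is 2.25 min and the run is 6.66 first half-lives, which leaves 13.1%, and that flask holds 11.4%.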